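**Retrosynthetic overview**
1. Target ⇐ C2-OH-directed epoxidation of the 1(10)-alkene (last ring, the oxirane) ⇐ 8-O-angeloylation of a macrocyclic 8-alcohol.
2. Ten-membered ring ⇐ intramolecular chromium allylation across C7–C8: a 3-(bromomethyl)butenolide serves as a lactone β-carbanion (homoenolate equivalent) towards the C8 aldehyde, setting C7 and C8 and unveiling the α-methylene lactone.
3. Butenolide (first ring) ⇐ ring-closing metathesis of the C6 2-(bromomethyl)acrylate; the C4=C5 alkene bearing CH2OH ⇐ trans-hydroalumination/iodination of a propargylic alcohol, then Stille hydroxymethylation.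
4. C6 and C2 carbinols ⇐ catalytic asymmetric alkynylation of crotonaldehyde and asymmetric propargylation of an enal made by carboalumination of a butynyl silyl ether.
5. Ring order: butenolide → ten-membered carbocycle → epoxide.

Assumption: germacrane numbering (C1–C15) is used in the text and the target is taken as drawn, 1R,2S,6R,7R,8S,10R. The facial sense of the two catalyst-controlled additions (steps 3 and 5) is assumed as stated; the mirror-image catalyst would be used if it proved opposite.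

**Route**

Step 1
Reactants: 1 tert-butyl(but-3-yn-1-yloxy)dimethylsilane
Product: 4 (E)-5-[(tert-butyldimethylsilyl)oxy]-3-methylpent-2-en-1-ol, via alkenyldimethylalane 2 (not isolated), via lithium alkenylaluminate 3 (not isolated)
Conditions: AlMe3 (2.5 equiv), Cp2ZrCl2 (0.25 equiv), CH2Cl2, 0 °C to rt; n-BuLi, THF/hexane, −78 °C; (CH2O)n, −78 °C to rt; aq. Rochelle salt
Reagents that add atoms: trimethylaluminium C[Al](C)C; paraformaldehyde C=O
Why: Negishi zirconium-catalysed carboalumination adds CH3 and Al syn across the terminal alkyne (methyl on C10, Al on C1), and the derived aluminate is hydroxymethylated with retention, giving the E-trisubstituted C1=C10 alkene with C2 in place.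

Step 2
Reactants: 4 (E)-5-[(tert-butyldimethylsilyl)oxy]-3-methylpent-2-en-1-ol
Product: 5 (E)-5-[(tert-butyldimethylsilyl)oxy]-3-methylpent-2-enal
Conditions: MnO2 (15 equiv), CH2Cl2, rt
Reagents that add atoms: none
Why: Allylic oxidation on manganese dioxide stops at the enal and leaves the silyl ether and the E-alkene untouched.

Step 3
Reactants: 5 (E)-5-[(tert-butyldimethylsilyl)oxy]-3-methylpent-2-enal; 6 allenylboronic acid pinacol ester
Product: 7 (4S,5E)-8-[(tert-butyldimethylsilyl)oxy]-6-methyloct-5-en-1-yn-4-ol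
Conditions: (S)-TRIP phosphoric acid (10 mol %), 4 Å MS, toluene, −20 °C; aq. NaHCO3
Reagents that add atoms: none
Why: Chiral-phosphoric-acid-catalysed propargylation (SE2' addition of the allenylboronate through a closed six-membered transition state) gives the terminal homopropargylic alcohol and sets C2 as S by catalyst control.

Step 4
Reactants: 7 (4S,5E)-8-[(tert-butyldimethylsilyl)oxy]-6-methyloct-5-en-1-yn-4-ol
Product: 8 (4S,5E)-4,8-bis[(tert-butyldimethylsilyl)oxy]-6-methyloct-5-en-1-yne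
Conditions: TBSCl, imidazole, DMF, rt
Reagents that add atoms: tert-butyldimethylsilyl chloride CC(C)(C)[Si](C)(C)Cl
Why: Standard silylation masks the C2 hydroxyl so that the later acylations at O6 and O8 are unambiguous.

Step 5
Reactants: 8 (4S,5E)-4,8-bis[(tert-butyldimethylsilyl)oxy]-6-methyloct-5-en-1-yne; 9 (E)-but-2-enal
Product: 11 (2E,4S,8S,9E)-8,12-bis[(tert-butyldimethylsilyl)oxy]-10-methyldodeca-2,9-dien-5-yn-4-ol, via alkynylzinc species 10 (not isolated)
Conditions: Me2Zn (2.5 equiv), (R,R)-ProPhenol (20 mol %), Ph3PO (40 mol %), toluene, 0 °C; then 9 (2 equiv), 4 °C; aq. NH4Cl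
Reagents that add atoms: none
Why: Zinc–ProPhenol-catalysed asymmetric alkynylation adds the zinc acetylide 1,2 to the enal and sets the C6 carbinol as S by catalyst control, the remote C2 centre having no influence.

Step 6
Reactants: 11 (2E,4S,8S,9E)-8,12-bis[(tert-butyldimethylsilyl)oxy]-10-methyldodeca-2,9-dien-5-yn-4-ol
Product: 13 (2E,4S,5Z,8S,9E)-8,12-bis[(tert-butyldimethylsilyl)oxy]-6-iodo-10-methyldodeca-2,5,9-trien-4-ol, via cyclic alkenylaluminate 12 (not isolated)
Conditions: NaAlH2(OCH2CH2OCH3)2 (Red-Al, 3 equiv), THF, 0 °C to rt; EtOAc; I2, −78 °C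
Reagents that add atoms: iodine II
Why: Hydroxyl-directed trans-hydroalumination of the propargylic alcohol puts H on C5 and Al on C4 in a five-membered alkoxyaluminate, and iodinolysis with retention gives the vinyl iodide with iodine cis to C6, which fixes the C4=C5 geometry.

Step 7
Reactants: 13 (2E,4S,5Z,8S,9E)-8,12-bis[(tert-butyldimethylsilyl)oxy]-6-iodo-10-methyldodeca-2,5,9-trien-4-ol; 14 (tributylstannyl)methanol
Product: 15 (2Z,4S,5E)-2-[(2S,3E)-2,6-bis[(tert-butyldimethylsilyl)oxy]-4-methylhex-3-en-1-yl]hepta-2,5-diene-1,4-diol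
Conditions: Pd(PPh3)4 (5 mol %), dioxane, 90 °C
Reagents that add atoms: none
Why: Stille (Kosugi–Migita) coupling transfers the hydroxymethyl group with retention of alkene geometry, so C15 ends up cis to C6 as in the target.

Step 8
Reactants: 15 (2Z,4S,5E)-2-[(2S,3E)-2,6-bis[(tert-butyldimethylsilyl)oxy]-4-methylhex-3-en-1-yl]hepta-2,5-diene-1,4-diol
Product: 16 (2E,4S,5Z,8S,9E)-8,12-bis[(tert-butyldimethylsilyl)oxy]-6-{[(tert-butyldiphenylsilyl)oxy]methyl}-10-methyldodeca-2,5,9-trien-4-ol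
Conditions: TBDPSCl (1.05 equiv), imidazole, CH2Cl2, −20 to 0 °C
Reagents that add atoms: tert-butyldiphenylsilyl chloride CC(C)(C)[Si](Cl)(c1ccccc1)c1ccccc1
Why: The primary allylic hydroxyl is silylated far faster than the hindered secondary one, and the robust TBDPS group is chosen so that the primary TBS ether at C8 can be removed selectively later.

Step 9
Reactants: 16 (2E,4S,5Z,8S,9E)-8,12-bis[(tert-butyldimethylsilyl)oxy]-6-{[(tert-butyldiphenylsilyl)oxy]methyl}-10-methyldodeca-2,5,9-trien-4-ol; 17 2-(bromomethyl)prop-2-enoic acid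
Product: 18 (2E,4S,5Z,8S,9E)-8,12-bis[(tert-butyldimethylsilyl)oxy]-6-{[(tert-butyldiphenylsilyl)oxy]methyl}-10-methyldodeca-2,5,9-trien-4-yl 2-(bromomethyl)prop-2-enoate
Conditions: DCC (1.3 equiv), DMAP (5 mol %), CH2Cl2, 0 °C
Reagents that add atoms: none
Why: Steglich esterification acylates O6 with retention at C6, and the low DMAP loading at 0 °C spares the allylic bromide.

Step 10
Reactants: 18 (2E,4S,5Z,8S,9E)-8,12-bis[(tert-butyldimethylsilyl)oxy]-6-{[(tert-butyldiphenylsilyl)oxy]methyl}-10-methyldodeca-2,5,9-trien-4-yl 2-(bromomethyl)prop-2-enoate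
Product: 19 (5R)-3-(bromomethyl)-5-[(1Z,4S,5E)-4,8-bis[(tert-butyldimethylsilyl)oxy]-2-{[(tert-butyldiphenylsilyl)oxy]methyl}-6-methylocta-1,5-dien-1-yl]furan-2(5H)-one
Conditions: second-generation Grubbs catalyst RuCl2(=CHPh)(PCy3)(SIMes) (10 mol %), toluene (0.005 M), 80 °C
Reagents that add atoms: none
Why: Ring-closing metathesis between the propenyl group and the acrylate forms the butenolide with loss of propene, the two trisubstituted alkenes being inert and C6 untouched (the R descriptor is only a priority change).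

Step 11
Reactants: 19 (5R)-3-(bromomethyl)-5-[(1Z,4S,5E)-4,8-bis[(tert-butyldimethylsilyl)oxy]-2-{[(tert-butyldiphenylsilyl)oxy]methyl}-6-methylocta-1,5-dien-1-yl]furan-2(5H)-one
Product: 20 (5R)-3-(bromomethyl)-5-[(1Z,4S,5E)-4-[(tert-butyldimethylsilyl)oxy]-2-{[(tert-butyldiphenylsilyl)oxy]methyl}-8-hydroxy-6-methylocta-1,5-dien-1-yl]furan-2(5H)-one
Conditions: CSA (10 mol %), MeOH/CH2Cl2 (1:1), 0 °C
Reagents that add atoms: none
Why: Acid-catalysed methanolysis cleaves the unhindered primary TBS ether much faster than the secondary TBS and the TBDPS ethers, and these amine-free conditions do not alkylate with the allylic bromide.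

Step 12
Reactants: 20 (5R)-3-(bromomethyl)-5-[(1Z,4S,5E)-4-[(tert-butyldimethylsilyl)oxy]-2-{[(tert-butyldiphenylsilyl)oxy]methyl}-8-hydroxy-6-methylocta-1,5-dien-1-yl]furan-2(5H)-one
Product: 21 (3E,5S,7Z)-8-[(2R)-4-(bromomethyl)-5-oxo-2,5-dihydrofuran-2-yl]-5-[(tert-butyldimethylsilyl)oxy]-7-{[(tert-butyldiphenylsilyl)oxy]methyl}-3-methylocta-3,7-dienal
Conditions: Dess–Martin periodinane, NaHCO3, CH2Cl2, 0 °C; used at once
Reagents that add atoms: none
Why: Buffered Dess–Martin oxidation gives the β,γ-unsaturated aldehyde without moving the alkene into conjugation and tolerates the allylic bromide.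

Step 13
Reactants: 21 (3E,5S,7Z)-8-[(2R)-4-(bromomethyl)-5-oxo-2,5-dihydrofuran-2-yl]-5-[(tert-butyldimethylsilyl)oxy]-7-{[(tert-butyldiphenylsilyl)oxy]methyl}-3-methylocta-3,7-dienal
Product: 23 (3aR,4S,6E,8S,10Z,11aR)-8-[(tert-butyldimethylsilyl)oxy]-10-{[(tert-butyldiphenylsilyl)oxy]methyl}-4-hydroxy-6-methyl-3-methylidene-3a,4,5,8,9,11a-hexahydrocyclodeca[b]furan-2(3H)-one, via allylchromium species 22 (not isolated)
Conditions: CrCl2 (8 equiv), DMF/THF (1:1), rt, syringe-pump addition of 21 over 10 h (final 0.002 M); aq. NH4Cl, pH 7 work-up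
Reagents that add atoms: none
Why: Proposed new method: two equivalents of divalent chromium insert into the allylic C–Br bond to give an allylchromium that is a lactone β-carbanion (homoenolate equivalent), and this adds through its γ-carbon C7 (normally the electrophilic β-carbon of the butenolide) to the electrophilic C8 aldehyde in a chair six-membered transition state, anti to the C6 side chain (6,7-trans lactone) and with C6 and C9 both pseudo-equatorial (7,8-anti, hence 8S), regenerating the exo-methylene; the closest known chemistry is the intermolecular Barbier reaction of 3-(bromomethyl)furan-2(5H)-ones with aldehydes together with Nozaki–Hiyama–Kishi-type allylative closure of ten-membered germacrane rings.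

Step 14
Reactants: 23 (3aR,4S,6E,8S,10Z,11aR)-8-[(tert-butyldimethylsilyl)oxy]-10-{[(tert-butyldiphenylsilyl)oxy]methyl}-4-hydroxy-6-methyl-3-methylidene-3a,4,5,8,9,11a-hexahydrocyclodeca[b]furan-2(3H)-one; 24 (Z)-2-methylbut-2-enoic acid (angelic acid)
Product: 26 (3aR,4S,6E,8S,10Z,11aR)-8-[(tert-butyldimethylsilyl)oxy]-10-{[(tert-butyldiphenylsilyl)oxy]methyl}-6-methyl-3-methylidene-2-oxo-2,3,3a,4,5,8,9,11a-octahydrocyclodeca[b]furan-4-yl (2Z)-2-methylbut-2-enoate, via mixed anhydride 25 (not isolated)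
Conditions: 24 (3 equiv), 2,4,6-trichlorobenzoyl chloride (3 equiv), Et3N, toluene, rt, 2 h; then 23, 80 °C
Reagents that add atoms: none
Why: Yamaguchi-type mixed-anhydride esterification without DMAP acylates the only free hydroxyl (O8) at the unhindered angeloyl carbonyl and avoids Z-to-E isomerisation to the tiglate.

Step 15
Reactants: 26 (3aR,4S,6E,8S,10Z,11aR)-8-[(tert-butyldimethylsilyl)oxy]-10-{[(tert-butyldiphenylsilyl)oxy]methyl}-6-methyl-3-methylidene-2-oxo-2,3,3a,4,5,8,9,11a-octahydrocyclodeca[b]furan-4-yl (2Z)-2-methylbut-2-enoate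
Product: 27 (3aR,4S,6E,8S,10Z,11aR)-8-hydroxy-10-(hydroxymethyl)-6-methyl-3-methylidene-2-oxo-2,3,3a,4,5,8,9,11a-octahydrocyclodeca[b]furan-4-yl (2Z)-2-methylbut-2-enoate
Conditions: HF·pyridine, pyridine, THF, 0 °C to rt
Reagents that add atoms: none
Why: Buffered fluoride desilylation removes both silyl ethers without touching the angelate, the α-methylene lactone or the stereocentres.

Step 16
Reactants: 27 (3aR,4S,6E,8S,10Z,11aR)-8-hydroxy-10-(hydroxymethyl)-6-methyl-3-methylidene-2-oxo-2,3,3a,4,5,8,9,11a-octahydrocyclodeca[b]furan-4-yl (2Z)-2-methylbut-2-enoate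
Product: 28 (1R,2S,6R,7R,8S,10R)-8-angeloyloxy-1,10-epoxy-2,15-dihydroxygermacra-4,11(13)-dien-12,6-olide (the target)
Conditions: mCPBA (1.05 equiv), NaHCO3, CH2Cl2, −20 to 0 °C
Reagents that add atoms: 3-chloroperoxybenzoic acid O=C(OO)c1cccc(Cl)c1
Why: Henbest-type hydroxyl-directed peracid epoxidation attacks the most electron-rich alkene (C1=C10) from its outer face, with H2 eclipsing the alkene to avoid A(1,3) strain with the C14 methyl so that the 2-OH delivers the peracid, giving the threo (1R,10R) epoxy alcohol; the 4,5-alkene is deactivated by the allylic lactone oxygen and the two enoates are electron-poor.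

**Compound list**
1 | tert-butyl(but-3-yn-1-yloxy)dimethylsilane | C#CCCO[Si](C)(C)C(C)(C)C | starting material
2 | (E)-[4-(tert-butyldimethylsilyloxy)-2-methylbut-1-en-1-yl]dimethylalane | C[Al](C)/C=C(\C)CCO[Si](C)(C)C(C)(C)C | intermediate (not isolated)
3 | lithium butyl[(E)-4-(tert-butyldimethylsilyloxy)-2-methylbut-1-en-1-yl]dimethylaluminate | [Li+].CCCC[Al-](C)(C)/C=C(\C)CCO[Si](C)(C)C(C)(C)C | intermediate (not isolated)
4 | (E)-5-[(tert-butyldimethylsilyl)oxy]-3-methylpent-2-en-1-ol | OC/C=C(\C)CCO[Si](C)(C)C(C)(C)C | intermediate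
5 | (E)-5-[(tert-butyldimethylsilyl)oxy]-3-methylpent-2-enal | O=C/C=C(\C)CCO[Si](C)(C)C(C)(C)C | intermediate
6 | allenylboronic acid pinacol ester | C=C=CB1OC(C)(C)C(C)(C)O1 | starting material
7 | (4S,5E)-8-[(tert-butyldimethylsilyl)oxy]-6-methyloct-5-en-1-yn-4-ol | C#CC[C@H](O)/C=C(\C)CCO[Si](C)(C)C(C)(C)C | intermediate
8 | (4S,5E)-4,8-bis[(tert-butyldimethylsilyl)oxy]-6-methyloct-5-en-1-yne | C#CC[C@H](O[Si](C)(C)C(C)(C)C)/C=C(\C)CCO[Si](C)(C)C(C)(C)C | intermediate
9 | (E)-but-2-enal (crotonaldehyde) | C/C=C/C=O | starting material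
10 | methylzinc acetylide of 8 | C[Zn]C#CC[C@H](O[Si](C)(C)C(C)(C)C)/C=C(\C)CCO[Si](C)(C)C(C)(C)C | intermediate (not isolated)
11 | (2E,4S,8S,9E)-8,12-bis[(tert-butyldimethylsilyl)oxy]-10-methyldodeca-2,9-dien-5-yn-4-ol | C/C=C/[C@H](O)C#CC[C@H](O[Si](C)(C)C(C)(C)C)/C=C(\C)CCO[Si](C)(C)C(C)(C)C | intermediate
12 | sodium five-membered alkoxy(alkenyl)aluminate from 11 (O6 and C4 on Al, two 2-methoxyethoxy ligands) | [Na+].COCCO[Al-]1(OCCOC)O[C@@H](/C=C/C)C=C1C[C@H](O[Si](C)(C)C(C)(C)C)/C=C(\C)CCO[Si](C)(C)C(C)(C)C | intermediate (not isolated)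
13 | (2E,4S,5Z,8S,9E)-8,12-bis[(tert-butyldimethylsilyl)oxy]-6-iodo-10-methyldodeca-2,5,9-trien-4-ol | C/C=C/[C@H](O)/C=C(\I)C[C@H](O[Si](C)(C)C(C)(C)C)/C=C(\C)CCO[Si](C)(C)C(C)(C)C | intermediate
14 | (tributylstannyl)methanol | OC[Sn](CCCC)(CCCC)CCCC | starting material
15 | (2Z,4S,5E)-2-[(2S,3E)-2,6-bis[(tert-butyldimethylsilyl)oxy]-4-methylhex-3-en-1-yl]hepta-2,5-diene-1,4-diol | C/C=C/[C@H](O)/C=C(\CO)C[C@H](O[Si](C)(C)C(C)(C)C)/C=C(\C)CCO[Si](C)(C)C(C)(C)C | intermediate
16 | (2E,4S,5Z,8S,9E)-8,12-bis[(tert-butyldimethylsilyl)oxy]-6-{[(tert-butyldiphenylsilyl)oxy]methyl}-10-methyldodeca-2,5,9-trien-4-ol | C/C=C/[C@H](O)/C=C(\CO[Si](c1ccccc1)(c1ccccc1)C(C)(C)C)C[C@H](O[Si](C)(C)C(C)(C)C)/C=C(\C)CCO[Si](C)(C)C(C)(C)C | intermediate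
17 | 2-(bromomethyl)prop-2-enoic acid | C=C(CBr)C(=O)O | starting material
18 | (2E,4S,5Z,8S,9E)-8,12-bis[(tert-butyldimethylsilyl)oxy]-6-{[(tert-butyldiphenylsilyl)oxy]methyl}-10-methyldodeca-2,5,9-trien-4-yl 2-(bromomethyl)prop-2-enoate | C/C=C/[C@H](OC(=O)C(=C)CBr)/C=C(\CO[Si](c1ccccc1)(c1ccccc1)C(C)(C)C)C[C@H](O[Si](C)(C)C(C)(C)C)/C=C(\C)CCO[Si](C)(C)C(C)(C)C | intermediate
19 | (5R)-3-(bromomethyl)-5-[(1Z,4S,5E)-4,8-bis[(tert-butyldimethylsilyl)oxy]-2-{[(tert-butyldiphenylsilyl)oxy]methyl}-6-methylocta-1,5-dien-1-yl]furan-2(5H)-one | CC(C)(C)[Si](C)(C)OCC/C(C)=C/[C@@H](O[Si](C)(C)C(C)(C)C)C/C(CO[Si](c1ccccc1)(c1ccccc1)C(C)(C)C)=C/[C@H]1OC(=O)C(CBr)=C1 | intermediate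
20 | (5R)-3-(bromomethyl)-5-[(1Z,4S,5E)-4-[(tert-butyldimethylsilyl)oxy]-2-{[(tert-butyldiphenylsilyl)oxy]methyl}-8-hydroxy-6-methylocta-1,5-dien-1-yl]furan-2(5H)-one | OCC/C(C)=C/[C@@H](O[Si](C)(C)C(C)(C)C)C/C(CO[Si](c1ccccc1)(c1ccccc1)C(C)(C)C)=C/[C@H]1OC(=O)C(CBr)=C1 | intermediate
21 | (3E,5S,7Z)-8-[(2R)-4-(bromomethyl)-5-oxo-2,5-dihydrofuran-2-yl]-5-[(tert-butyldimethylsilyl)oxy]-7-{[(tert-butyldiphenylsilyl)oxy]methyl}-3-methylocta-3,7-dienal | O=CC/C(C)=C/[C@@H](O[Si](C)(C)C(C)(C)C)C/C(CO[Si](c1ccccc1)(c1ccccc1)C(C)(C)C)=C/[C@H]1OC(=O)C(CBr)=C1 | intermediate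
22 | dichloro(allyl)chromium derived from 21 (CrCl2 on C13) | O=CC/C(C)=C/[C@@H](O[Si](C)(C)C(C)(C)C)C/C(CO[Si](c1ccccc1)(c1ccccc1)C(C)(C)C)=C/[C@H]1OC(=O)C(C[Cr](Cl)Cl)=C1 | intermediate (not isolated)
23 | (3aR,4S,6E,8S,10Z,11aR)-8-[(tert-butyldimethylsilyl)oxy]-10-{[(tert-butyldiphenylsilyl)oxy]methyl}-4-hydroxy-6-methyl-3-methylidene-3a,4,5,8,9,11a-hexahydrocyclodeca[b]furan-2(3H)-one | C=C1C(=O)O[C@@H]2/C=C(\CO[Si](c3ccccc3)(c3ccccc3)C(C)(C)C)C[C@H](O[Si](C)(C)C(C)(C)C)/C=C(\C)C[C@H](O)[C@@H]12 | intermediate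
24 | (Z)-2-methylbut-2-enoic acid (angelic acid) | C/C=C(/C)C(=O)O | starting material
25 | (Z)-2-methylbut-2-enoic 2,4,6-trichlorobenzoic anhydride | C/C=C(/C)C(=O)OC(=O)c1c(Cl)cc(Cl)cc1Cl | intermediate (not isolated)
26 | (3aR,4S,6E,8S,10Z,11aR)-8-[(tert-butyldimethylsilyl)oxy]-10-{[(tert-butyldiphenylsilyl)oxy]methyl}-6-methyl-3-methylidene-2-oxo-2,3,3a,4,5,8,9,11a-octahydrocyclodeca[b]furan-4-yl (2Z)-2-methylbut-2-enoate | C=C1C(=O)O[C@@H]2/C=C(\CO[Si](c3ccccc3)(c3ccccc3)C(C)(C)C)C[C@H](O[Si](C)(C)C(C)(C)C)/C=C(\C)C[C@H](OC(=O)/C(C)=C\C)[C@@H]12 | intermediate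
27 | (3aR,4S,6E,8S,10Z,11aR)-8-hydroxy-10-(hydroxymethyl)-6-methyl-3-methylidene-2-oxo-2,3,3a,4,5,8,9,11a-octahydrocyclodeca[b]furan-4-yl (2Z)-2-methylbut-2-enoate | C=C1C(=O)O[C@@H]2/C=C(\CO)C[C@H](O)/C=C(\C)C[C@H](OC(=O)/C(C)=C\C)[C@@H]12 | intermediate
28 | (1R,2S,6R,7R,8S,10R)-8-angeloyloxy-1,10-epoxy-2,15-dihydroxygermacra-4,11(13)-dien-12,6-olide | C=C1C(=O)O[C@@H]2/C=C(\CO)C[C@H](O)[C@H]3O[C@]3(C)C[C@H](OC(=O)/C(C)=C\C)[C@@H]12 | target

**Step count and risks**

Total step count: 16. Longest linear sequence: 16 steps, from 1.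

The three steps most likely to fail:

Step 13 (macrocyclising C7–C8 allylation). The risks are oligomerisation, α-attack giving a twelve-membered ring, the wrong C8 epimer and 6→8 translactonisation of the product. The fallback sets out from alcohol 20 and replaces the in-situ organochromium by an isolated allylmetal. The allylic bromide is exchanged for tin (Bu3SnSnBu3, Pd2(dba)3, THF, rt) to give the allylstannane alcohol F1. Dess–Martin oxidation gives the stannyl aldehyde F2. This is closed by Lewis-acid-promoted intramolecular allylstannane addition (BF3·OEt2, CH2Cl2, −78 °C, 0.002 M; SE2' through C7 in an open transition state). The route is rejoined at 23.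

Step 16 (chemo- and face-selective epoxidation of the free diol). The risks are competing hydroxyl-directed epoxidation of the 4,5-alkene by the C15 alcohol and acid-triggered transannular cyclisation of the 1,10-epoxide. The fallback sets out from the bis-silyl ether 26 and epoxidises before deprotection with dimethyldioxirane (acetone, −20 °C, neutral). With the 4,5-alkene shielded by the CH2OTBDPS group and deactivated by the lactone oxygen, outer-face attack on the crown conformer of the 1(10)-alkene gives the bis-silyl epoxide F3. HF·pyridine then removes both silyl groups, rejoining at 28.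

Step 5 (asymmetric alkynylation of an enal with a valuable alkyne). The risks are low conversion, low ee and conjugate addition. The fallback sets out from alkyne 8: deprotonation with n-BuLi and acylation with N-methoxy-N-methyl-(E)-but-2-enamide gives the ynone F4. Midland reduction with (S)-Alpine-borane (B-isopinocampheyl-9-borabicyclo[3.3.1]nonane, neat, rt) sets the carbinol by reagent control, with the alkyne as the small group. The route is rejoined at 11.

**Further compounds**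
F1 | step 13 | (5R)-5-[(1Z,4S,5E)-4-[(tert-butyldimethylsilyl)oxy]-2-{[(tert-butyldiphenylsilyl)oxy]methyl}-8-hydroxy-6-methylocta-1,5-dien-1-yl]-3-[(tributylstannyl)methyl]furan-2(5H)-one | OCC/C(C)=C/[C@@H](O[Si](C)(C)C(C)(C)C)C/C(CO[Si](c1ccccc1)(c1ccccc1)C(C)(C)C)=C/[C@H]1OC(=O)C(C[Sn](CCCC)(CCCC)CCCC)=C1
F2 | step 13 | (3E,5S,7Z)-5-[(tert-butyldimethylsilyl)oxy]-7-{[(tert-butyldiphenylsilyl)oxy]methyl}-3-methyl-8-{(2R)-5-oxo-4-[(tributylstannyl)methyl]-2,5-dihydrofuran-2-yl}octa-3,7-dienal | O=CC/C(C)=C/[C@@H](O[Si](C)(C)C(C)(C)C)C/C(CO[Si](c1ccccc1)(c1ccccc1)C(C)(C)C)=C/[C@H]1OC(=O)C(C[Sn](CCCC)(CCCC)CCCC)=C1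
F3 | step 16 | (1R,2S,6R,7R,8S,10R)-8-angeloyloxy-2-[(tert-butyldimethylsilyl)oxy]-15-[(tert-butyldiphenylsilyl)oxy]-1,10-epoxygermacra-4,11(13)-dien-12,6-olide | C=C1C(=O)O[C@@H]2/C=C(\CO[Si](c3ccccc3)(c3ccccc3)C(C)(C)C)C[C@H](O[Si](C)(C)C(C)(C)C)[C@H]3O[C@]3(C)C[C@H](OC(=O)/C(C)=C\C)[C@@H]12
F4 | step 5 | (2E,8S,9E)-8,12-bis[(tert-butyldimethylsilyl)oxy]-10-methyldodeca-2,9-dien-5-yn-4-one | C/C=C/C(=O)C#CC[C@H](O[Si](C)(C)C(C)(C)C)/C=C(\C)CCO[Si](C)(C)C(C)(C)C
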